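**Strategy.** The pyran of the 3,4-diaryl chroman is cut across C3–C4 and O1–C2. This gives a ring A ortho-quinone methide (O1=C8a–C4a=C4, ring E on C4) and the ring B (E)-β-methoxystyrene. A single chiral-phosphoric-acid-catalysed [4+2] step closes the pyran, forms both bonds and sets C3 and C4 trans. The feature exploited is the ortho relationship between the ring A phenol oxygen O1 and the doubly benzylic C4. The precursor is an ortho-hydroxybenzhydrol that joins rings A and E and already carries the (R)-isoflavan unit (Evans alkylation, Mitsunobu closure). Ring E regiochemistry is fixed by formylating the still symmetric resorcinol.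

Key step: step 18

Remarks on the chemistry (assumptions):
- Labels: chroman 1 = O1, C2, C3, C4, C4a, C8a with benzo ring A; ring B on C3; ring E on C4 (E1 on C4, E2 OMe, E4 OH, E6 on the isoflavan); isoflavan unit = second chroman (O1', C2', C3', C4') with benzo ring D. The target is (3R,4S)-trans and 3'R.
- E1 and E5 of a ring E carrying E2-OMe and E4-OBn cannot be told apart by halogenation, and ring D is equally activated. The E1 carbon is therefore introduced as a formyl group on the symmetric resorcinol, its hydrogen bond to the E2 hydroxyl differentiates the two oxygens, and the benzhydrol is assembled from a ring E aldehyde and a ring A aryllithium.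
- 5-(Benzyloxy)-2-bromophenol is taken to be a catalogue compound.
- The phosphoric acid is defined as the enantiomer that gives the (3R,4S) series; the sense of induction is to be checked on a small scale.

**Route**

Step 1
Reactants: 1 methyl 2-(3,5-dihydroxyphenyl)acetate
Product: 3 methyl 2-(2-formyl-3,5-dihydroxyphenyl)acetate, via aryl dimethyliminium chloride 2 (not isolated)
Conditions: POCl3, DMF, MeCN, 0 °C → rt; then H2O, 50 °C
Reagents that add atoms: N,N-dimethylformamide CN(C)C=O (formyl carbon); water O (formyl oxygen)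
Why: Vilsmeier–Haack formylation, in which the chloroiminium ion attacks the position para to one hydroxyl and ortho to the other (E1, identical with E5 by the local symmetry of the ring), as in the formylation of orcinol, and the iminium salt is hydrolysed on work-up.

Step 2
Reactants: 3 methyl 2-(2-formyl-3,5-dihydroxyphenyl)acetate
Product: 4 methyl 2-[5-(benzyloxy)-2-formyl-3-hydroxyphenyl]acetate
Conditions: BnBr (1.05 equiv), NaHCO3, KI (cat.), MeCN, 60 °C
Reagents that add atoms: benzyl bromide BrCc1ccccc1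
Why: Williamson etherification under weak base, selective for the E4 hydroxyl because the E2 hydroxyl is tied up in a hydrogen bond to the formyl oxygen, as in the standard mono-alkylation of 2,4-dihydroxybenzaldehyde.

Step 3
Reactants: 4 methyl 2-[5-(benzyloxy)-2-formyl-3-hydroxyphenyl]acetate
Product: 5 methyl 2-[5-(benzyloxy)-2-formyl-3-methoxyphenyl]acetate
Conditions: MeI, K2CO3, DMF, rt
Reagents that add atoms: iodomethane CI
Why: Williamson methylation of the remaining chelated phenol under more forcing conditions fixes E2 as the methyl ether, while carbonate is too weak to deprotonate the arylacetate CH2.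

Step 4
Reactants: 5 methyl 2-[5-(benzyloxy)-2-formyl-3-methoxyphenyl]acetate
Product: 6 methyl 2-[5-(benzyloxy)-3-methoxy-2-vinylphenyl]acetate
Conditions: Ph3PCH3Br, NaHMDS, THF, 0 °C; then 5, −78 → 0 °C
Reagents that add atoms: methyltriphenylphosphonium bromide C[P+](c1ccccc1)(c1ccccc1)c1ccccc1.[Br-]
Why: Wittig methylenation masks the E1 carbon as a vinyl group, which is inert to hydroxide, enolate, borohydride, fluoride and Mitsunobu conditions and, unlike an acetal of so electron-rich an aldehyde, also to the acidic work-up of step 5.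

Step 5
Reactants: 6 methyl 2-[5-(benzyloxy)-3-methoxy-2-vinylphenyl]acetate
Product: 7 2-[5-(benzyloxy)-3-methoxy-2-vinylphenyl]acetic acid
Conditions: LiOH·H2O, THF/MeOH/H2O, rt; then 1 M HCl to pH 3, 0 °C
Reagents that add atoms: lithium hydroxide [Li+].[OH-] (carboxyl oxygen)
Why: Saponification of an unhindered methyl ester, with the styrene and the aryl ethers inert to aqueous hydroxide and to brief cold acidification.

Step 6
Reactants: 7 2-[5-(benzyloxy)-3-methoxy-2-vinylphenyl]acetic acid; 8 (R)-4-benzyl-2-oxazolidinone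
Product: 10 (R)-4-benzyl-3-{2-[5-(benzyloxy)-3-methoxy-2-vinylphenyl]acetyl}oxazolidin-2-one, via mixed pivalic anhydride 9 (not isolated)
Conditions: PivCl, Et3N, THF, −20 °C; then 8, LiCl, −20 °C → rt
Reagents that add atoms: none
Why: N-Acylation of the Evans auxiliary through the mixed pivalic anhydride, in which LiCl/Et3N activates the oxazolidinone and attack occurs at the less hindered arylacetyl carbonyl.

Step 7
Reactants: 11 4-(benzyloxy)-2-hydroxybenzaldehyde
Product: 12 4-(benzyloxy)-2-(triisopropylsilyloxy)benzaldehyde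
Conditions: TIPSCl, imidazole, DMAP (cat.), DMF, rt
Reagents that add atoms: chlorotriisopropylsilane CC(C)[Si](Cl)(C(C)C)C(C)C
Why: Silylation of the phenol as the bulky TIPS ether, chosen because it resists migration to the benzylic oxygen in step 8 and attack by the enolate in step 10.

Step 8
Reactants: 12 4-(benzyloxy)-2-(triisopropylsilyloxy)benzaldehyde
Product: 13 [4-(benzyloxy)-2-(triisopropylsilyloxy)phenyl]methanol
Conditions: NaBH4, THF/MeOH, 0 °C
Reagents that add atoms: none
Why: Borohydride reduction of the aldehyde to the benzylic alcohol, which leaves the aryl silyl and benzyl ethers untouched.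

Step 9
Reactants: 13 [4-(benzyloxy)-2-(triisopropylsilyloxy)phenyl]methanol
Product: 14 4-(benzyloxy)-1-(bromomethyl)-2-(triisopropylsilyloxy)benzene
Conditions: CBr4, PPh3, CH2Cl2, 0 °C; used at once
Reagents that add atoms: carbon tetrabromide BrC(Br)(Br)Br
Why: Appel bromination under neutral conditions converts the benzylic alcohol into the bromide without acid that would remove the silyl ether.

Step 10
Reactants: 10 (R)-4-benzyl-3-{2-[5-(benzyloxy)-3-methoxy-2-vinylphenyl]acetyl}oxazolidin-2-one; 14 4-(benzyloxy)-1-(bromomethyl)-2-(triisopropylsilyloxy)benzene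
Product: 16 (R)-4-benzyl-3-{(R)-2-[5-(benzyloxy)-3-methoxy-2-vinylphenyl]-3-[4-(benzyloxy)-2-(triisopropylsilyloxy)phenyl]propanoyl}oxazolidin-2-one, via sodium Z-enolate 15 (not isolated)
Conditions: NaHMDS, THF, −78 °C; then 14, −78 → −40 °C
Reagents that add atoms: none
Why: Evans asymmetric alkylation, in which the chelated Z-enolate is attacked by the benzylic bromide on the face opposite the auxiliary benzyl group; this sets the future C3' as R (the R auxiliary is required because the aryl group outranks the incoming CH2Ar).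

Step 11
Reactants: 16 (R)-4-benzyl-3-{(R)-2-[5-(benzyloxy)-3-methoxy-2-vinylphenyl]-3-[4-(benzyloxy)-2-(triisopropylsilyloxy)phenyl]propanoyl}oxazolidin-2-one
Product: 17 (R)-2-[5-(benzyloxy)-3-methoxy-2-vinylphenyl]-3-[4-(benzyloxy)-2-(triisopropylsilyloxy)phenyl]propan-1-ol
Conditions: LiBH4, MeOH (1 equiv), THF, 0 °C
Reagents that add atoms: none
Why: Reductive cleavage of the imide with LiBH4 gives the primary alcohol without epimerising the α-aryl stereocentre and without touching the styrene or the ethers.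

Step 12
Reactants: 17 (R)-2-[5-(benzyloxy)-3-methoxy-2-vinylphenyl]-3-[4-(benzyloxy)-2-(triisopropylsilyloxy)phenyl]propan-1-ol
Product: 18 5-(benzyloxy)-2-{(R)-2-[5-(benzyloxy)-3-methoxy-2-vinylphenyl]-3-hydroxypropyl}phenol
Conditions: TBAF, THF, 0 °C
Reagents that add atoms: none
Why: Fluoride cleavage of the aryl silyl ether frees the ring D phenol, and nothing else in the molecule is fluoride-labile.

Step 13
Reactants: 18 5-(benzyloxy)-2-{(R)-2-[5-(benzyloxy)-3-methoxy-2-vinylphenyl]-3-hydroxypropyl}phenol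
Product: 19 (R)-7-(benzyloxy)-3-[5-(benzyloxy)-3-methoxy-2-vinylphenyl]chroman
Conditions: PPh3, THF, 0 °C; DIAD added slowly, 0 °C → rt
Reagents that add atoms: none
Why: Intramolecular Mitsunobu etherification, a 6-exo-tet displacement of the activated primary alcohol by the phenoxide, closes the isoflavan pyran without involving the stereocentre.

Step 14
Reactants: 19 (R)-7-(benzyloxy)-3-[5-(benzyloxy)-3-methoxy-2-vinylphenyl]chroman
Product: 20 4-(benzyloxy)-2-[(R)-7-(benzyloxy)chroman-3-yl]-6-methoxybenzaldehyde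
Conditions: OsO4 (cat.), NaIO4, 2,6-lutidine, dioxane/H2O, rt
Reagents that add atoms: osmium tetroxide O=[Os](=O)(=O)=O (delivers the aldehyde oxygen); sodium periodate [Na+].[O-]I(=O)(=O)=O (restores that oxygen on osmium)
Why: Lemieux–Johnson cleavage (catalytic dihydroxylation followed by periodate glycol cleavage) unmasks the E1 aldehyde under buffered conditions to which the aryl and benzyl ethers are inert.

Step 15
Reactants: 20 4-(benzyloxy)-2-[(R)-7-(benzyloxy)chroman-3-yl]-6-methoxybenzaldehyde; 21 5-(benzyloxy)-2-bromophenol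
Product: 23 5-(benzyloxy)-2-[{4-(benzyloxy)-2-[(R)-7-(benzyloxy)chroman-3-yl]-6-methoxyphenyl}(hydroxy)methyl]phenol (both carbinol epimers), via lithium 5-(benzyloxy)-2-lithiophenoxide 22 (not isolated)
Conditions: 21 (3 equiv), n-BuLi (6 equiv), Et2O, −78 → 0 °C; then 20, THF, −78 → 0 °C; pH 7 buffer; Et3N-deactivated silica
Reagents that add atoms: none
Why: Halogen–lithium exchange on the lithium phenoxide gives the ortho-lithiated phenoxide, which undergoes 1,2-addition to the hindered, non-enolisable aldehyde to give the ortho-hydroxybenzhydrol as two carbinol epimers that converge in step 18.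

Step 16
Reactants: 24 2,3-dihydroxy-4-methoxybenzaldehyde
Product: 25 2,3-bis(benzyloxy)-4-methoxybenzaldehyde
Conditions: BnBr (2.4 equiv), K2CO3, DMF, 60 °C
Reagents that add atoms: benzyl bromide BrCc1ccccc1
Why: Double Williamson benzylation of the catechol under standard carbonate conditions.

Step 17
Reactants: 25 2,3-bis(benzyloxy)-4-methoxybenzaldehyde
Product: 26 (E)-2,3-bis(benzyloxy)-4-methoxy-1-(2-methoxyvinyl)benzene
Conditions: MeOCH2PPh3Cl, KOtBu, THF, 0 °C; then 25, 0 °C → rt; chromatography (AgNO3-doped silica if required)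
Reagents that add atoms: (methoxymethyl)triphenylphosphonium chloride COC[P+](c1ccccc1)(c1ccccc1)c1ccccc1.[Cl-]
Why: Wittig methoxymethylenation with a non-stabilised ylide should give both geometric isomers, of which the E isomer, the one step 18 needs, is isolated by chromatography.

Step 18
Reactants: 23 5-(benzyloxy)-2-[{4-(benzyloxy)-2-[(R)-7-(benzyloxy)chroman-3-yl]-6-methoxyphenyl}(hydroxy)methyl]phenol; 26 (E)-2,3-bis(benzyloxy)-4-methoxy-1-(2-methoxyvinyl)benzene
Product: 28 (3R,4S)-7-(benzyloxy)-4-{4-(benzyloxy)-2-[(R)-7-(benzyloxy)chroman-3-yl]-6-methoxyphenyl}-3-[2,3-bis(benzyloxy)-4-methoxyphenyl]-2-methoxychroman (C2 epimers), via ortho-quinone methide 27 (not isolated)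
Conditions: TRIP [3,3'-bis(2,4,6-triisopropylphenyl)-1,1'-binaphthyl-2,2'-diyl hydrogen phosphate] (10 mol %, the enantiomer that leads to the 3R,4S series), 26 (2 equiv), 5 Å MS, toluene, 0 °C → rt
Reagents that add atoms: none
Why: The acid protonates the doubly benzylic carbinol, water leaves with help from the para benzyloxy group and the ortho oxygen of ring A, and the quinone methide 27 stays hydrogen-bonded to the phosphate through its carbonyl oxygen. The aryl-bearing carbon of the enol ether then adds to the methide carbon C4 while the developing oxocarbenium carbon C2 is captured by O1, an asynchronous inverse-electron-demand hetero-Diels–Alder reaction whose closest known type is the chiral-phosphoric-acid-catalysed [4+2] reaction of in situ ortho-quinone methides with enol ethers and styrenes. The pyran closes in this [4+2] mode (in the stepwise limit a 6-exo-trig capture of the oxocarbenium ion by the phenolic oxygen). C4 is set by the catalyst, whose binaphthyl pocket leaves one face of the bound methide open, and C3 is set relative to C4 by the E alkene reacting with methoxy endo and ring B exo, which places the two aryl groups trans; C2 is not controlled and is removed in step 19. The step needs face selectivity under catalyst control, which is possible because ring E rotates about C4–E1 so that the resident C3' centre blocks neither face permanently, and regioselectivity, which the opposite polarisation of the two partners secures. The sieves take up the water so that the enol ether, used in excess, is not hydrolysed.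

Step 19
Reactants: 28 (3R,4S)-7-(benzyloxy)-4-{4-(benzyloxy)-2-[(R)-7-(benzyloxy)chroman-3-yl]-6-methoxyphenyl}-3-[2,3-bis(benzyloxy)-4-methoxyphenyl]-2-methoxychroman (C2 epimers)
Product: 29 (3R,4S)-7-(benzyloxy)-4-{4-(benzyloxy)-2-[(R)-7-(benzyloxy)chroman-3-yl]-6-methoxyphenyl}-3-[2,3-bis(benzyloxy)-4-methoxyphenyl]chroman
Conditions: Et3SiH, BF3·OEt2, CH2Cl2, −78 → −30 °C
Reagents that add atoms: none
Why: Ionic hydrogenation, in which BF3 ionises the C2 acetal to the cyclic oxocarbenium ion and the silane reduces it to the C2 methylene at low temperature, so that both C2 epimers converge and the benzyl ethers and the three stereocentres are untouched.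

Step 20
Reactants: 29 (3R,4S)-7-(benzyloxy)-4-{4-(benzyloxy)-2-[(R)-7-(benzyloxy)chroman-3-yl]-6-methoxyphenyl}-3-[2,3-bis(benzyloxy)-4-methoxyphenyl]chroman
Product: 30 (3R,4S)-3-(2,3-dihydroxy-4-methoxyphenyl)-4-{4-hydroxy-2-[(R)-7-hydroxychroman-3-yl]-6-methoxyphenyl}chroman-7-ol
Conditions: H2 (1 atm), Pd/C, EtOAc/MeOH, rt; work-up under argon
Reagents that add atoms: none
Why: Catalytic hydrogenolysis removes the five benzyl ethers, and since no other C–O bond is benzylic the two chromans, the methyl ethers and the stereocentres remain.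

**Compound list**

1 | methyl 2-(3,5-dihydroxyphenyl)acetate | COC(=O)Cc1cc(O)cc(O)c1 | starting material
2 | [2,4-dihydroxy-6-(2-methoxy-2-oxoethyl)benzylidene]dimethyliminium chloride | COC(=O)Cc1cc(O)cc(O)c1C=[N+](C)C.[Cl-] | intermediate
3 | methyl 2-(2-formyl-3,5-dihydroxyphenyl)acetate | COC(=O)Cc1cc(O)cc(O)c1C=O | intermediate
4 | methyl 2-[5-(benzyloxy)-2-formyl-3-hydroxyphenyl]acetate | COC(=O)Cc1cc(OCc2ccccc2)cc(O)c1C=O | intermediate
5 | methyl 2-[5-(benzyloxy)-2-formyl-3-methoxyphenyl]acetate | COC(=O)Cc1cc(OCc2ccccc2)cc(OC)c1C=O | intermediate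
6 | methyl 2-[5-(benzyloxy)-3-methoxy-2-vinylphenyl]acetate | COC(=O)Cc1cc(OCc2ccccc2)cc(OC)c1C=C | intermediate
7 | 2-[5-(benzyloxy)-3-methoxy-2-vinylphenyl]acetic acid | OC(=O)Cc1cc(OCc2ccccc2)cc(OC)c1C=C | intermediate
8 | (R)-4-benzyl-2-oxazolidinone | O=C1N[C@H](Cc2ccccc2)CO1 | starting material
9 | 2-[5-(benzyloxy)-3-methoxy-2-vinylphenyl]acetic pivalic anhydride | CC(C)(C)C(=O)OC(=O)Cc1cc(OCc2ccccc2)cc(OC)c1C=C | intermediate
10 | (R)-4-benzyl-3-{2-[5-(benzyloxy)-3-methoxy-2-vinylphenyl]acetyl}oxazolidin-2-one | O=C(Cc1cc(OCc2ccccc2)cc(OC)c1C=C)N1[C@H](Cc2ccccc2)COC1=O | intermediate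
11 | 4-(benzyloxy)-2-hydroxybenzaldehyde | O=Cc1ccc(OCc2ccccc2)cc1O | starting material
12 | 4-(benzyloxy)-2-(triisopropylsilyloxy)benzaldehyde | O=Cc1ccc(OCc2ccccc2)cc1O[Si](C(C)C)(C(C)C)C(C)C | intermediate
13 | [4-(benzyloxy)-2-(triisopropylsilyloxy)phenyl]methanol | OCc1ccc(OCc2ccccc2)cc1O[Si](C(C)C)(C(C)C)C(C)C | intermediate
14 | 4-(benzyloxy)-1-(bromomethyl)-2-(triisopropylsilyloxy)benzene | BrCc1ccc(OCc2ccccc2)cc1O[Si](C(C)C)(C(C)C)C(C)C | intermediate
15 | sodium Z-enolate of 10 | [Na+].[O-]/C(=C\c1cc(OCc2ccccc2)cc(OC)c1C=C)N1[C@H](Cc2ccccc2)COC1=O | intermediate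
16 | (R)-4-benzyl-3-{(R)-2-[5-(benzyloxy)-3-methoxy-2-vinylphenyl]-3-[4-(benzyloxy)-2-(triisopropylsilyloxy)phenyl]propanoyl}oxazolidin-2-one | O=C([C@H](Cc1ccc(OCc2ccccc2)cc1O[Si](C(C)C)(C(C)C)C(C)C)c1cc(OCc2ccccc2)cc(OC)c1C=C)N1[C@H](Cc2ccccc2)COC1=O | intermediate
17 | (R)-2-[5-(benzyloxy)-3-methoxy-2-vinylphenyl]-3-[4-(benzyloxy)-2-(triisopropylsilyloxy)phenyl]propan-1-ol | OC[C@H](Cc1ccc(OCc2ccccc2)cc1O[Si](C(C)C)(C(C)C)C(C)C)c1cc(OCc2ccccc2)cc(OC)c1C=C | intermediate
18 | 5-(benzyloxy)-2-{(R)-2-[5-(benzyloxy)-3-methoxy-2-vinylphenyl]-3-hydroxypropyl}phenol | OC[C@H](Cc1ccc(OCc2ccccc2)cc1O)c1cc(OCc2ccccc2)cc(OC)c1C=C | intermediate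
19 | (R)-7-(benzyloxy)-3-[5-(benzyloxy)-3-methoxy-2-vinylphenyl]chroman | C=Cc1c(OC)cc(OCc2ccccc2)cc1[C@@H]1COc2cc(OCc3ccccc3)ccc2C1 | intermediate
20 | 4-(benzyloxy)-2-[(R)-7-(benzyloxy)chroman-3-yl]-6-methoxybenzaldehyde | O=Cc1c(OC)cc(OCc2ccccc2)cc1[C@@H]1COc2cc(OCc3ccccc3)ccc2C1 | intermediate
21 | 5-(benzyloxy)-2-bromophenol | Oc1cc(OCc2ccccc2)ccc1Br | starting material
22 | lithium 5-(benzyloxy)-2-lithiophenoxide | [Li]Oc1cc(OCc2ccccc2)ccc1[Li] | intermediate
23 | 5-(benzyloxy)-2-[{4-(benzyloxy)-2-[(R)-7-(benzyloxy)chroman-3-yl]-6-methoxyphenyl}(hydroxy)methyl]phenol, both carbinol epimers | OC(c1ccc(OCc2ccccc2)cc1O)c1c(OC)cc(OCc2ccccc2)cc1[C@@H]1COc2cc(OCc3ccccc3)ccc2C1 | intermediate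
24 | 2,3-dihydroxy-4-methoxybenzaldehyde | COc1ccc(C=O)c(O)c1O | starting material
25 | 2,3-bis(benzyloxy)-4-methoxybenzaldehyde | COc1ccc(C=O)c(OCc2ccccc2)c1OCc1ccccc1 | intermediate
26 | (E)-2,3-bis(benzyloxy)-4-methoxy-1-(2-methoxyvinyl)benzene | CO/C=C/c1ccc(OC)c(OCc2ccccc2)c1OCc1ccccc1 | intermediate
27 | 3-(benzyloxy)-6-{4-(benzyloxy)-2-[(R)-7-(benzyloxy)chroman-3-yl]-6-methoxybenzylidene}cyclohexa-2,4-dien-1-one (ortho-quinone methide) | O=C1C=C(OCc2ccccc2)C=CC1=Cc1c(OC)cc(OCc2ccccc2)cc1[C@@H]1COc2cc(OCc3ccccc3)ccc2C1 | intermediate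
28 | (3R,4S)-7-(benzyloxy)-4-{4-(benzyloxy)-2-[(R)-7-(benzyloxy)chroman-3-yl]-6-methoxyphenyl}-3-[2,3-bis(benzyloxy)-4-methoxyphenyl]-2-methoxychroman, C2 epimers | COc1ccc(c(OCc2ccccc2)c1OCc1ccccc1)[C@@H]1C(OC)Oc2cc(OCc3ccccc3)ccc2[C@H]1c1c(OC)cc(OCc2ccccc2)cc1[C@@H]1COc2cc(OCc3ccccc3)ccc2C1 | intermediate
29 | (3R,4S)-7-(benzyloxy)-4-{4-(benzyloxy)-2-[(R)-7-(benzyloxy)chroman-3-yl]-6-methoxyphenyl}-3-[2,3-bis(benzyloxy)-4-methoxyphenyl]chroman | COc1ccc(c(OCc2ccccc2)c1OCc1ccccc1)[C@@H]1COc2cc(OCc3ccccc3)ccc2[C@H]1c1c(OC)cc(OCc2ccccc2)cc1[C@@H]1COc2cc(OCc3ccccc3)ccc2C1 | intermediate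
30 | (3R,4S)-3-(2,3-dihydroxy-4-methoxyphenyl)-4-{4-hydroxy-2-[(R)-7-hydroxychroman-3-yl]-6-methoxyphenyl}chroman-7-ol | COc1ccc([C@@H]2COc3cc(O)ccc3[C@H]2c2c(OC)cc(O)cc2[C@@H]2COc3cc(O)ccc3C2)c(O)c1O | target

**Step count and risks**

Total steps: 20. Longest linear sequence: 15 (steps 1–6, 10–15, 18–20).

Steps most likely to fail:

1. Step 18. The hindered methide may react slowly, so that hydrolysis of the enol ether or self-condensation of the methide competes, and face or trans selectivity may be poor if the catalyst does not override the resident stereocentre. The fallback moves stereocontrol from the acid to an enamine. It sets out from 23 and 26. Compound 23 is treated with p-toluenesulfinic acid (CH2Cl2/H2O) to give the sulfone 5-(benzyloxy)-2-[{4-(benzyloxy)-2-[(R)-7-(benzyloxy)chroman-3-yl]-6-methoxyphenyl}(tosyl)methyl]phenol F1, a stable, base-triggered source of the same methide 27. Compound 26 is hydrolysed (aq. HCl, THF) to 2-[2,3-bis(benzyloxy)-4-methoxyphenyl]acetaldehyde F2. F1 and F2 are combined with NaHCO3 and the enantiomer of 2-[diphenyl(trimethylsilyloxy)methyl]pyrrolidine that leads to 3R. This is the known secondary-amine-catalysed Michael addition of aldehydes to ortho-quinone methides, and after hemiacetalisation it gives the 3,4-trans 2-hydroxychroman (lactol) F3. Methanol with PPTS converts F3 into the methyl acetal, and the route is rejoined at 28.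

2. Step 19. Lewis-acid ionisation of the acetal may open the pyran at the aryl oxygen, leading to retro-addition or to reduction of the open-chain oxocarbenium ion, or C3 may be scrambled by elimination to the 4H-chromene before hydride capture. The fallback avoids any oxocarbenium ion at C2. It sets out from 28, which is hydrolysed (aq. AcOH, THF) to the lactol F3. NaBH4 reduces the open hydroxy-aldehyde form to the diol 5-(benzyloxy)-2-{(1S,2R)-1-{4-(benzyloxy)-2-[(R)-7-(benzyloxy)chroman-3-yl]-6-methoxyphenyl}-2-[2,3-bis(benzyloxy)-4-methoxyphenyl]-3-hydroxypropyl}phenol F4. A Mitsunobu etherification (PPh3, DIAD) recloses the pyran, and the route is rejoined at 29.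

3. Step 17. The Wittig reaction may show poor geometric selectivity and the two isomers may be hard to separate. The fallback is the stereospecific Horner–Wittig route. It sets out from 25, to which lithiated (methoxymethyl)diphenylphosphine oxide (LDA, THF, −78 °C) is added. Of the two crystalline β-hydroxy phosphine oxides, rel-(1R,2S)-1-[2,3-bis(benzyloxy)-4-methoxyphenyl]-2-(diphenylphosphoryl)-2-methoxyethanol F5 is separated. Its syn elimination with NaH in THF can give only the E enol ether, and the route is rejoined at 26.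

**Further compounds**

F1 | step 18 | 5-(benzyloxy)-2-[{4-(benzyloxy)-2-[(R)-7-(benzyloxy)chroman-3-yl]-6-methoxyphenyl}(tosyl)methyl]phenol | Cc1ccc(cc1)S(=O)(=O)C(c1ccc(OCc2ccccc2)cc1O)c1c(OC)cc(OCc2ccccc2)cc1[C@@H]1COc2cc(OCc3ccccc3)ccc2C1
F2 | step 18 | 2-[2,3-bis(benzyloxy)-4-methoxyphenyl]acetaldehyde | COc1ccc(CC=O)c(OCc2ccccc2)c1OCc1ccccc1
F3 | step 18 | (3R,4S)-7-(benzyloxy)-4-{4-(benzyloxy)-2-[(R)-7-(benzyloxy)chroman-3-yl]-6-methoxyphenyl}-3-[2,3-bis(benzyloxy)-4-methoxyphenyl]chroman-2-ol (lactol, C2 epimers) | COc1ccc(c(OCc2ccccc2)c1OCc1ccccc1)[C@@H]1C(O)Oc2cc(OCc3ccccc3)ccc2[C@H]1c1c(OC)cc(OCc2ccccc2)cc1[C@@H]1COc2cc(OCc3ccccc3)ccc2C1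
F4 | step 19 | 5-(benzyloxy)-2-{(1S,2R)-1-{4-(benzyloxy)-2-[(R)-7-(benzyloxy)chroman-3-yl]-6-methoxyphenyl}-2-[2,3-bis(benzyloxy)-4-methoxyphenyl]-3-hydroxypropyl}phenol | COc1ccc(c(OCc2ccccc2)c1OCc1ccccc1)[C@H](CO)[C@@H](c1ccc(OCc2ccccc2)cc1O)c1c(OC)cc(OCc2ccccc2)cc1[C@@H]1COc2cc(OCc3ccccc3)ccc2C1
F5 | step 17 | rel-(1R,2S)-1-[2,3-bis(benzyloxy)-4-methoxyphenyl]-2-(diphenylphosphoryl)-2-methoxyethanol (racemic) | COc1ccc([C@@H](O)[C@@H](OC)P(=O)(c2ccccc2)c2ccccc2)c(OCc2ccccc2)c1OCc1ccccc1
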